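The numbers in the tables are simulated for substances that don't exist; scatter was added.

0.60 M of reagent meets 1 M of starting material in Monday's run, and yet the starting material stops at 75.9% of its charge, with target at 0%. Saturday's run, with 110 mM of precatalyst against 70 mM, stops at 76.1%. The new flask repeats these charges with 50 mM of precatalyst.

| flask | starting material | reagent | second substrate | precatalyst | remark | time |
|---|---|---|---|---|---|---|
| Monday's | 1 M | 0.60 M | 1 M | 70 mM | run made earlier |  |
| Saturday's | 1 M | 0.60 M | 1 M | 110 mM | run made earlier |  |
| flask | 1.0 M | 0.600 M | 1.00 M | 50 mM |  | 80 min |

| run | time / min | target / % | starting material / % |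
|---|---|---|---|
| Monday's | 2.00 | 2.9 | 96.8 |
| Monday's | 5.00 | 9.0 | 86.8 |
| Monday's | 10.0 | 8.6 | 78.6 |
| Monday's | 20.0 | 2.7 | 75.7 |
| Monday's | 50.0 | 0 | 75.9 |
| Saturday's | 2.00 | 4.4 | 95.1 |
| Saturday's | 5.00 | 10.7 | 84.0 |
| Saturday's | 10.0 | 9.1 | 77.1 |
| Saturday's | 20.0 | 2.4 | 76.3 |
| Saturday's | 50.0 | 0 | 76.1 |

(standard deviation of a reading: 0.3 percentage points)

* the best time, 80 min at the latest, for target
* the amount of target, in percent of the starting material charged, at that time
* the first time at which target reaches 4.7%, in the same percent, in min



These numbers seem not to go together: Monday's reagent equals 60.0% of the starting material, but the starting material loses 24.1%. The stops of the two runs differ by 0.2 percentage points at a scatter of 0.3 points, so I look to the reagent, not the precatalyst. I suppose that reagent is the limiting reagent and that the second substrate, charged at 1 M, takes what the starting material does not. The two runs give 0.400 for the reagent share, the amount of starting material lost per amount of reagent charged. The new flask differs from these runs in its precatalyst charge, and the two stops lie within 0.2 points of each other, so I hold the share constant as my own estimate. For the new flask I reckon a loss of 0.240 M, a stop at 76.0%.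

The forecast holds that “the 24% conversion limit does not depend on catalyst”, and gives 8.6% of target at 7.8 min, with 4.7% first reached at 3.5 min.

The flask gives 9.38% at 8.24 min, and reaches 4.7% first at 3.33 min, all within the forecast's margins.

    target → over-reaction product (k = 0.170 min⁻¹)
    starting material + reagent + catalyst → catalyst + target (k = 3.20 M⁻² min⁻¹)
    second substrate + reagent + catalyst → catalyst + second product (k = 5.20 M⁻² min⁻¹)
    precatalyst → catalyst (k = 0.150 min⁻¹)

At 80.0 min the flask holds 76.0% starting material, 24.0% over-reaction product and 0% reagent, with the second product at 0.360 M. A neighbouring flask is charged with 0.15 M of reagent, its other charges and time held. The share gives a loss of 0.0600 M, which is 6.00% of the starting material charged, so a stop at 94.0%. At 80.0 min the neighbouring flask holds 0% reagent, 94.2% starting material and 5.78% over-reaction product.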